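The retrosynthesis removes the two silyl groups and cuts the Cb–aryl bond (Cb is the benzylic CH2 on C4). It then takes C4–H back to the alkene C4=Cb and C9H2OH (the arm on C3) back to an ester. Last, it cuts C2–C3 and O1–C5 of the oxolane together.
In the ring O1–C2(aryl)–C3(C9)–C4(Cb)–C5, the carbons C3, C5 and Cb sit around central C4 as a trimethylenemethane skeleton. O1–C2 is the carbonyl group of 3,4,5-trimethoxybenzaldehyde, so the only ring maps onto a (3+2) cycloaddition.
Forward, the donor is made in three steps: beta-keto ester, (E)-enol tosylate, then iron-catalysed coupling with Me3SiCH2MgCl. The cycloaddition then builds the oxolane.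
Ester reduction, silylation and a hydroboration/Suzuki–Miyaura sequence attach the guaiacyl ring, and one fluoride step frees both hydroxyl groups.
C2 (R) comes from the chiral phosphoramidite on palladium, and C3 is set trans to C2 in the ring closure. C4 comes from 9-BBN adding opposite the C3 arm, which leaves Cb cis to C9.

Key step: step 4

Assumption: the sense of induction of the phosphoramidite with this donor cannot be predicted with certainty, so the ligand antipode is taken to be the one that leads to (2R); the mirror-image ligand is equally accessible.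

Step 1
Reactants: 1 acetoxyacetyl chloride; 2 potassium methyl malonate
Product: 4 methyl 4-acetoxy-3-oxobutanoate, via acylmalonate half-ester 3 (not isolated)
Conditions: 2, MgCl2, Et3N, MeCN, 0 °C to rt; then 1, 0 °C to rt; 1 M HCl work-up
Reagents that add atoms: none
Why: Acylation of the chelated magnesium enolate of the malonate half-ester, followed by loss of CO2 on acidification (malonate half-ester route to beta-keto esters), should spare the primary acetate because the soft enolate reacts only at the far more electrophilic acyl chloride.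

Step 2
Reactants: 4 methyl 4-acetoxy-3-oxobutanoate
Product: 5 methyl (E)-4-acetoxy-3-(tosyloxy)but-2-enoate
Conditions: TsCl, N-methylimidazole, Et3N, CH2Cl2, 0 °C
Reagents that add atoms: p-toluenesulfonyl chloride, Cc1ccc(cc1)S(=O)(=O)Cl
Why: O-Sulfonylation of the beta-keto ester enolate by the TsCl/N-methylimidazole adduct under non-chelating amine conditions is a known stereoselective enol tosylation that places the sulfonate anti to the ester (E), and only the doubly activated C2 position enolises.

Step 3
Reactants: 5 methyl (E)-4-acetoxy-3-(tosyloxy)but-2-enoate; 6 (trimethylsilyl)methylmagnesium chloride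
Product: 7 methyl (E)-4-acetoxy-3-[(trimethylsilyl)methyl]but-2-enoate
Conditions: Fe(acac)3 (5 mol %), 6 (1.2 equiv), THF/NMP, −20 to 0 °C
Reagents that add atoms: none
Why: Iron-catalysed Kumada-type coupling of beta-sulfonyloxy enoates with alkyl Grignard reagents is fast below 0 °C and keeps the alkene geometry, so Me3SiCH2 should replace the tosylate before the bulky Grignard reagent attacks either ester, and no zerovalent palladium or nickel is present to ionise the allylic acetate.

Step 4
Reactants: 7 methyl (E)-4-acetoxy-3-[(trimethylsilyl)methyl]but-2-enoate; 8 3,4,5-trimethoxybenzaldehyde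
Product: 9 methyl (2R,3R)-4-methylidene-2-(3,4,5-trimethoxyphenyl)oxolane-3-carboxylate
Conditions: Pd(dba)2 (5 mol %), BINOL-derived phosphoramidite of trans-2,5-di(2-naphthyl)pyrrolidine (10 mol %), In(acac)3 (10 mol %), 7 (1.5 equiv), toluene, 23–45 °C
Reagents that add atoms: none
Why: Zerovalent palladium ionises the allylic acetate of 7 and the freed acetate removes the silyl group, giving a zwitterionic trimethylenemethane–palladium complex with the negative charge on the ester-bearing carbon; this carbon adds to the carbonyl carbon of 8 (C2–C3), and the alkoxide, held on indium, then attacks a CH2 terminus of the pi-allyl unit (O1–C5). The closest known reaction is the palladium-catalysed trimethylenemethane (3+2) cycloaddition of aryl aldehydes to 2-aryl-4-methylideneoxolanes under chiral phosphoramidite control, and donors carrying an acceptor group (cyano, acyl, carboxy) are known to bond through the substituted carbon, the family to which 7 belongs. The oxolane closes in a 5-exo-tet-type allylic substitution in which O1 displaces palladium at C5 and the C4=Cb bond is left outside the ring. C2 is controlled by the ligand on palladium, which lets the bound nucleophile reach only the Re face of the aldehyde, and C3 is controlled by the ring closure, since addition of the stabilised carbanion is reversible and the adduct that places aryl and ester on opposite ring faces closes fastest. The step needs regioselectivity (the ester fixes the charge, hence the bond, at C3), 1,2-chemoselectivity (8 has no enolisable position and no second acceptor site, and In(acac)3 activates the carbonyl group and keeps the alkoxide from being silylated) and survival of the deconjugated alkene, which the almost neutral medium should allow because the acetate ends up as Me3SiOAc.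

Step 5
Reactants: 9 methyl (2R,3R)-4-methylidene-2-(3,4,5-trimethoxyphenyl)oxolane-3-carboxylate
Product: 10 [(2R,3S)-4-methylidene-2-(3,4,5-trimethoxyphenyl)oxolan-3-yl]methanol
Conditions: LiAlH4, Et2O, −20 to 0 °C; Na2SO4·10H2O quench
Reagents that add atoms: none
Why: Hydride reduction of the ester at low temperature is faster than deprotonation at the allylic alpha-carbon, so C3 and the exocyclic alkene should pass through unchanged (the C3 descriptor changes from R to S only because the priorities change).

Step 6
Reactants: 10 [(2R,3S)-4-methylidene-2-(3,4,5-trimethoxyphenyl)oxolan-3-yl]methanol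
Product: 11 tert-butyl(dimethyl){[(2R,3S)-4-methylidene-2-(3,4,5-trimethoxyphenyl)oxolan-3-yl]methoxy}silane
Conditions: TBSCl, imidazole, CH2Cl2, 0 °C to rt
Reagents that add atoms: tert-butyldimethylsilyl chloride, CC(C)(C)[Si](C)(C)Cl
Why: Standard silylation of a primary alcohol with a silyl chloride and imidazole puts a bulky arm on C3 that should shield one alkene face in step 8.

Step 7
Reactants: 12 4-bromo-2-methoxyphenol
Product: 13 (4-bromo-2-methoxyphenoxy)tri(propan-2-yl)silane
Conditions: TIPSCl, imidazole, DMF, rt
Reagents that add atoms: triisopropylsilyl chloride, CC(C)[Si](Cl)(C(C)C)C(C)C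
Why: Silylation masks the acidic phenol, which as a phenoxide would slow oxidative addition in the coupling, and the hindered triisopropylsilyl ether should survive aqueous phosphate.

Step 8
Reactants: 11 tert-butyl(dimethyl){[(2R,3S)-4-methylidene-2-(3,4,5-trimethoxyphenyl)oxolan-3-yl]methoxy}silane; 13 (4-bromo-2-methoxyphenoxy)tri(propan-2-yl)silane
Product: 15 tert-butyl{[(2R,3S,4S)-4-{[3-methoxy-4-(triisopropylsilyloxy)phenyl]methyl}-2-(3,4,5-trimethoxyphenyl)oxolan-3-yl]methoxy}dimethylsilane, via B-alkyl-9-BBN adduct 14 (not isolated)
Conditions: 9-BBN, THF, 0 °C to rt; then 13, PdCl2(dppf) (5 mol %), aq. K3PO4, THF/DMF, 50 °C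
Reagents that add atoms: none
Why: In the hydroboration 9-BBN places boron on terminal Cb and delivers hydrogen to C4 from the face opposite the adjacent silyloxymethyl arm, so Cb ends cis to C9 (4S), and the B-alkyl Suzuki–Miyaura coupling then forms Cb–aryl without touching a stereocentre.

Step 9
Reactants: 15 tert-butyl{[(2R,3S,4S)-4-{[3-methoxy-4-(triisopropylsilyloxy)phenyl]methyl}-2-(3,4,5-trimethoxyphenyl)oxolan-3-yl]methoxy}dimethylsilane
Product: 16 4-{[(3S,4S,5R)-4-(hydroxymethyl)-5-(3,4,5-trimethoxyphenyl)oxolan-3-yl]methyl}-2-methoxyphenol (target)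
Conditions: TBAF, AcOH (3 equiv each), THF, 0 °C to rt
Reagents that add atoms: none
Why: Fluoride-induced cleavage of both silyl ethers, buffered with acetic acid so that the phenol stays protonated, should affect neither the methyl ethers nor the benzylic C2–O bond and leaves the three stereocentres as set.

Compound list
1 | acetoxyacetyl chloride | CC(=O)OCC(=O)Cl | starting material
2 | potassium methyl malonate | COC(=O)CC(=O)[O-].[K+] | starting material
3 | 2-(acetoxyacetyl)malonic acid monomethyl ester (magnesium chelate in the flask, labile centre undefined) | COC(=O)C(C(=O)O)C(=O)COC(C)=O | intermediate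
4 | methyl 4-acetoxy-3-oxobutanoate | COC(=O)CC(=O)COC(C)=O | intermediate
5 | methyl (E)-4-acetoxy-3-(tosyloxy)but-2-enoate | COC(=O)/C=C(/OS(=O)(=O)c1ccc(C)cc1)COC(C)=O | intermediate
6 | (trimethylsilyl)methylmagnesium chloride | C[Si](C)(C)C[Mg]Cl | starting material
7 | methyl (E)-4-acetoxy-3-[(trimethylsilyl)methyl]but-2-enoate | COC(=O)/C=C(\COC(C)=O)C[Si](C)(C)C | intermediate
8 | 3,4,5-trimethoxybenzaldehyde | COc1cc(C=O)cc(OC)c1OC | starting material
9 | methyl (2R,3R)-4-methylidene-2-(3,4,5-trimethoxyphenyl)oxolane-3-carboxylate | C=C1CO[C@@H](c2cc(OC)c(OC)c(OC)c2)[C@@H]1C(=O)OC | intermediate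
10 | [(2R,3S)-4-methylidene-2-(3,4,5-trimethoxyphenyl)oxolan-3-yl]methanol | C=C1CO[C@@H](c2cc(OC)c(OC)c(OC)c2)[C@@H]1CO | intermediate
11 | tert-butyl(dimethyl){[(2R,3S)-4-methylidene-2-(3,4,5-trimethoxyphenyl)oxolan-3-yl]methoxy}silane | C=C1CO[C@@H](c2cc(OC)c(OC)c(OC)c2)[C@@H]1CO[Si](C)(C)C(C)(C)C | intermediate
12 | 4-bromo-2-methoxyphenol | COc1cc(Br)ccc1O | starting material
13 | (4-bromo-2-methoxyphenoxy)tri(propan-2-yl)silane | COc1cc(Br)ccc1O[Si](C(C)C)(C(C)C)C(C)C | intermediate
14 | 9-{[(3S,4S,5R)-4-(tert-butyldimethylsilyloxymethyl)-5-(3,4,5-trimethoxyphenyl)oxolan-3-yl]methyl}-9-borabicyclo[3.3.1]nonane | C1CC2CCCC(C1)B2C[C@@H]1CO[C@@H](c2cc(OC)c(OC)c(OC)c2)[C@@H]1CO[Si](C)(C)C(C)(C)C | intermediate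
15 | tert-butyl{[(2R,3S,4S)-4-{[3-methoxy-4-(triisopropylsilyloxy)phenyl]methyl}-2-(3,4,5-trimethoxyphenyl)oxolan-3-yl]methoxy}dimethylsilane | COc1cc(C[C@@H]2CO[C@@H](c3cc(OC)c(OC)c(OC)c3)[C@@H]2CO[Si](C)(C)C(C)(C)C)ccc1O[Si](C(C)C)(C(C)C)C(C)C | intermediate
16 | 4-{[(3S,4S,5R)-4-(hydroxymethyl)-5-(3,4,5-trimethoxyphenyl)oxolan-3-yl]methyl}-2-methoxyphenol | COc1cc(C[C@@H]2CO[C@@H](c3cc(OC)c(OC)c(OC)c3)[C@@H]2CO)ccc1O | target

Total step count: 9. Longest linear sequence: 8 (steps 1–6, 8, 9).

Steps most likely to fail

Step 4. The ester-stabilised palladium complex may be protonated or consumed by self-reaction faster than it adds to the aldehyde. The C4=Cb alkene may also slip into conjugation with the ester, and reversible C–C bond formation may erode the face selection. The fallback replaces the cycloaddition by a radical ring closure; it sets out from 8 and comes back at 10. Vinylmagnesium bromide adds to 8 to give racemic 1-(3,4,5-trimethoxyphenyl)prop-2-en-1-ol F1. A Sharpless kinetic resolution follows (Ti(OiPr)4, L-(+)-diisopropyl tartrate, about 0.45 equiv t-BuOOH, 4 Å sieves, CH2Cl2, −20 °C). It epoxidises the faster-reacting (R)-carbinol to the erythro epoxy alcohol (S)-[(2R)-oxiran-2-yl](3,4,5-trimethoxyphenyl)methanol F2. NaH and propargyl bromide in THF then give (2R)-2-[(S)-(prop-2-yn-1-yloxy)(3,4,5-trimethoxyphenyl)methyl]oxirane F3. Cp2TiCl (from Cp2TiCl2 and Zn, THF, rt) opens the oxirane to the secondary beta-titanoxy radical at C3. This radical closes 5-exo-dig onto the alkyne (C3–C4) with the aryl and CH2O arms trans, and acidic work-up gives 10. In this variant C2 comes from the resolution, and the oxirane stereocentre is erased in the radical.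

Step 8. The borane may discriminate poorly between the two alkene faces, because the face it must use carries the C2 aryl group one atom further away. The hindered B-alkyl group may also transmetalate slowly. The fallback installs the aryl group first and the hydrogen second; it sets out from 11 and comes back at 16. Lemieux–Johnson cleavage (OsO4 cat., NaIO4, 2,6-lutidine, dioxane/H2O) gives (4S,5R)-4-(tert-butyldimethylsilyloxymethyl)-5-(3,4,5-trimethoxyphenyl)oxolan-3-one F4. Commercial 4-benzyloxy-3-methoxybenzyl alcohol and Ph3P·HBr give [4-(benzyloxy)-3-methoxybenzyl]triphenylphosphonium bromide F5. Its ylide (KHMDS, THF, −78 °C to rt) converts F4 in a Wittig reaction into tert-butyl({(2R,3S)-4-[(4-benzyloxy-3-methoxyphenyl)methylidene]-2-(3,4,5-trimethoxyphenyl)oxolan-3-yl}methoxy)dimethylsilane F6, either alkene geometry being usable. Brief hydrogenation (H2, Pd/C, EtOAc) should add hydrogen on the face away from the silyloxymethyl arm, where the C2 aryl group can rest on the catalyst surface. The same hydrogenation removes the benzyl ether, giving 4-{[(3S,4S,5R)-4-(tert-butyldimethylsilyloxymethyl)-5-(3,4,5-trimethoxyphenyl)oxolan-3-yl]methyl}-2-methoxyphenol F7. TBAF then gives 16.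

Step 3. The Grignard reagent may attack the acetate, substitute the allylic position of substrate or product, or the alkene geometry may be lost during the coupling. The fallback uses carbonyl olefination instead of cross-coupling; it sets out from 1 and 6 and comes back at 7. Copper-catalysed acylation of 6 with 1 (CuI, THF, −78 °C) gives 1-acetoxy-3-(trimethylsilyl)propan-2-one F8. A base-free Wittig olefination with methyl (triphenylphosphoranylidene)acetate (toluene, 60 °C) spares the base-sensitive alpha-silyl ketone and gives 7. Any Z isomer formed alongside would ionise to the same trimethylenemethane complex in step 4.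

Further compounds
F1 | step 4 | 1-(3,4,5-trimethoxyphenyl)prop-2-en-1-ol (racemic) | C=CC(O)c1cc(OC)c(OC)c(OC)c1
F2 | step 4 | (S)-[(2R)-oxiran-2-yl](3,4,5-trimethoxyphenyl)methanol | O[C@@H](c1cc(OC)c(OC)c(OC)c1)[C@H]1CO1
F3 | step 4 | (2R)-2-[(S)-(prop-2-yn-1-yloxy)(3,4,5-trimethoxyphenyl)methyl]oxirane | C#CCO[C@@H](c1cc(OC)c(OC)c(OC)c1)[C@H]1CO1
F4 | step 8 | (4S,5R)-4-(tert-butyldimethylsilyloxymethyl)-5-(3,4,5-trimethoxyphenyl)oxolan-3-one | O=C1CO[C@@H](c2cc(OC)c(OC)c(OC)c2)[C@@H]1CO[Si](C)(C)C(C)(C)C
F5 | step 8 | [4-(benzyloxy)-3-methoxybenzyl]triphenylphosphonium bromide | COc1cc(C[P+](c2ccccc2)(c2ccccc2)c2ccccc2)ccc1OCc1ccccc1.[Br-]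
F6 | step 8 | tert-butyl({(2R,3S)-4-[(4-benzyloxy-3-methoxyphenyl)methylidene]-2-(3,4,5-trimethoxyphenyl)oxolan-3-yl}methoxy)dimethylsilane (E/Z mixture) | COc1cc(C=C2CO[C@@H](c3cc(OC)c(OC)c(OC)c3)[C@@H]2CO[Si](C)(C)C(C)(C)C)ccc1OCc1ccccc1
F7 | step 8 | 4-{[(3S,4S,5R)-4-(tert-butyldimethylsilyloxymethyl)-5-(3,4,5-trimethoxyphenyl)oxolan-3-yl]methyl}-2-methoxyphenol | COc1cc(C[C@@H]2CO[C@@H](c3cc(OC)c(OC)c(OC)c3)[C@@H]2CO[Si](C)(C)C(C)(C)C)ccc1O
F8 | step 3 | 1-acetoxy-3-(trimethylsilyl)propan-2-one | CC(=O)OCC(=O)C[Si](C)(C)C
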